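**Retrosynthetic overview**

1. Target 30 comes from the tertiary silyl ether 28 by exchange of C1′–O for C1′–Br with retention (last step). The (E)-bromovinyl group comes from a Takai–Utimoto olefination of a C2 carbaldehyde. C1′ (Me, CH2Cl, O) comes from a chelation-controlled MeMgBr addition to a C5 chloromethyl ketone.
2. Both arms arise by ozonolysis of the C3=C4 enol ether of (1S,5R,7S)-7-chloro-1-methyl-8-oxabicyclo[3.2.1]octan-3-one 16. Bicycle C4 becomes C1′, bicycle C2 becomes Cα, and the ketone carbon is excised later. The C–Cl centre (oxolane C3) is set by exo-face diimide reduction of the chloroalkene.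
3. The bicycle comes from a (4+3) cycloaddition of 3-chloro-2-methylfuran 5 with the 2-(trimethylsilyloxy)allyl cation from 8; the racemate is resolved through a sulfoximine adduct.
4. Feature used: in the oxolane (O1, C2–C5) the bromovinyl carbon Cα on C2 and the side-chain carbon C1′ on C5 are cis. This is the arrangement of the bridgehead substituents C2 and C4 in an 8-oxabicyclo[3.2.1]octane whose oxygen bridge is O1.
5. Ring order: the furan ring is bought; the seven-membered carbocycle is closed across it in step 4 and opened again in step 9, which leaves the oxolane.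

Key step: step 4

Assumption: the (S,S)-enantiomer of lithium bis(1-phenylethyl)amide is taken to be the one that prefers H-4ax of 16 (by analogy with its sense on 4-substituted chair cyclohexanones); if a test on the meso parent ketone shows the opposite sense, the (R,R)-amide is used in step 8.

**Route**

Step 1
Reactants: 1 3-bromofuran
Product: 3 3-bromo-2-methylfuran, via 3-bromo-2-lithiofuran 2 (not isolated)
Conditions: LDA, THF, −78 °C; MeI, −78 °C → rt
Reagents that add atoms: iodomethane, CI
Why: Directed lithiation–alkylation: LDA removes the most acidic furan proton (C2, between O and Br) without bromine–lithium exchange, and the 2-lithiofuran is methylated by SN2 on iodomethane.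

Step 2
Reactants: 3 3-bromo-2-methylfuran
Product: 5 3-chloro-2-methylfuran, via 3-lithio-2-methylfuran 4 (not isolated)
Conditions: t-BuLi (2 equiv), Et2O, −78 °C; C2Cl6, −78 → 0 °C; distillation
Reagents that add atoms: hexachloroethane, ClC(Cl)(Cl)C(Cl)(Cl)Cl
Why: Bromine–lithium exchange followed by electrophilic chlorination: the 3-furyllithium keeps its position at −78 °C (C2 is blocked by methyl) and takes Cl+ from hexachloroethane.

Step 3
Reactants: 6 1,3-dichloroacetone
Product: 8 3-chloro-2-(trimethylsilyloxy)prop-1-ene, via chlorozinc enolate 7 (not isolated)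
Conditions: Zn–Cu couple, Me3SiCl, Et2O, rt → reflux; distillation
Reagents that add atoms: chlorotrimethylsilane, C[Si](C)(C)Cl
Why: Reductive silylation (Reformatsky-type): zinc inserts into one C–Cl bond to give the zinc enolate of chloroacetone, which is O-silylated as it forms, so the double bond sits regiospecifically at the reduced carbon.

Step 4
Reactants: 5 3-chloro-2-methylfuran; 8 3-chloro-2-(trimethylsilyloxy)prop-1-ene
Product: 11 rac-7-chloro-1-methyl-8-oxabicyclo[3.2.1]oct-6-en-3-one, via 2-(trimethylsilyloxy)allyl cation 9 (not isolated), via O-silyl oxocarbenium ion 10 (not isolated)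
Conditions: AgClO4, MeNO2, 0 °C; aq. NaHCO3
Reagents that add atoms: none
Why: Silver(I) pulls chloride from 8 to give the planar, symmetric 2-siloxyallyl cation 9, which adds across C2 and C5 of the furan diene (concerted but asynchronous, or stepwise with the first bond to the unsubstituted C5 and closure at the methyl-bearing C2) to the O-silyl oxocarbenium ion 10, and work-up removes silicon. The closest known reaction type is the (4+3) cycloaddition of furans with oxyallyl cations generated from 2-siloxyallyl halides and silver salts. One ring is closed, the seven-membered carbocycle C1–C7 of the bicycle, by intermolecular (4+3) annulation (4π of the furan, 2π over three carbons of the cation, suprafacial on both), the furan oxygen becoming the one-atom bridge. The two new stereocentres C1 and C5 are fixed relative to each other by the bicyclic geometry, since both bonds must form on the same furan face; the absolute sense is not controlled, both partners being achiral, and the racemate is resolved in steps 5 and 6. No regio- or endo/exo selectivity is needed because 9 is symmetric and carries only hydrogen at its termini; what is needed is cycloaddition in preference to proton loss after the first bond (furan alkylation at C5), and the non-nucleophilic medium (MeNO2, perchlorate, 0 °C) together with the cation-stabilising 2-methyl group at the closing carbon should secure it.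

Step 5
Reactants: 11 rac-7-chloro-1-methyl-8-oxabicyclo[3.2.1]oct-6-en-3-one; 12 (S)-N,S-dimethyl-S-phenylsulfoximine
Product: 14 (1S,3R,5R)-7-chloro-1-methyl-3-{[(S)-N-methyl-S-phenylsulfonimidoyl]methyl}-8-oxabicyclo[3.2.1]oct-6-en-3-ol, via lithiated sulfoximine 13 (not isolated)
Conditions: n-BuLi, THF, −78 °C; then 11, −78 °C; NH4Cl; separation of the diastereomers on SiO2 (or by crystallisation)
Reagents that add atoms: none
Why: Sulfoximine resolution of a ketone: the α-lithiated enantiopure sulfoximine adds 1,2 to the carbonyl from the less hindered equatorial (exo) side, which should set C3 as drawn, and turns the two ketone enantiomers into separable diastereomers whose configuration can be assigned by X-ray analysis against the known sulfur centre.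

Step 6
Reactants: 14 (1S,3R,5R)-sulfoximine adduct
Product: 15 (1S,5R)-7-chloro-1-methyl-8-oxabicyclo[3.2.1]oct-6-en-3-one
Conditions: toluene, 110 °C
Reagents that add atoms: none
Why: Thermal retro-addition of the β-hydroxy sulfoximine releases the ketone and the resolving agent; the bridgehead centres C1 and C5 cannot epimerise.

Step 7
Reactants: 15 (1S,5R)-7-chloro-1-methyl-8-oxabicyclo[3.2.1]oct-6-en-3-one
Product: 16 (1S,5R,7S)-7-chloro-1-methyl-8-oxabicyclo[3.2.1]octan-3-one
Conditions: KO2CN=NCO2K, AcOH, MeOH, 0 °C → rt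
Reagents that add atoms: none
Why: Diimide reduction: concerted syn transfer of two hydrogens to the strained chloroalkene from the open exo face (anti to the C2–C3–C4 bridge) places H exo and Cl endo at C7 (S), cis to C2 and C4, without hydrogenolysis of C–Cl or reduction of the ketone.

Step 8
Reactants: 16 (1S,5R,7S)-7-chloro-1-methyl-8-oxabicyclo[3.2.1]octan-3-one
Product: 18 (1S,5S,7S)-7-chloro-1-methyl-3-(triethylsilyloxy)-8-oxabicyclo[3.2.1]oct-3-ene, via lithium enolate 17 (not isolated)
Conditions: (S,S)-bis(1-phenylethyl)amine·HCl, n-BuLi (2 equiv), THF, −78 → 0 °C; Et3SiCl, then 16, −100 °C (in situ quench)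
Reagents that add atoms: chlorotriethylsilane, CC[Si](Cl)(CC)CC
Why: Kinetic deprotonation with a chiral lithium amide and O-silylation: the amide's preference for one axial α-proton and the shielding of H-2ax by the C1 methyl group point the same way (matched case), so the enolate should form towards C4 (numbering of 16 kept; the C5 descriptor changes only by the CIP rules).

Step 9
Reactants: 18 (1S,5S,7S)-7-chloro-1-methyl-3-(triethylsilyloxy)-8-oxabicyclo[3.2.1]oct-3-ene
Product: 20 methyl 2-[(2S,3S,5S)-3-chloro-5-formyl-2-methyloxolan-2-yl]acetate, via aldehyde acid 19 (not isolated)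
Conditions: O3, CH2Cl2/MeOH, −78 °C; Me2S, −78 °C → rt; then TMSCHN2, 0 °C
Reagents that add atoms: ozone, O=[O+][O-]; (trimethylsilyl)diazomethane, C[Si](C)(C)C=[N+]=[N-]
Why: Ozonolysis of a silyl enol ether cleaves C3=C4 into the C4 aldehyde and the C3 silyl ester, which methanol frees to the acid and TMS-diazomethane methylates; the carbocycle opens, the oxolane centres are untouched and the α-alkoxy aldehyde sees no base.

Step 10
Reactants: 20 methyl 2-[(2S,3S,5S)-3-chloro-5-formyl-2-methyloxolan-2-yl]acetate
Product: 21 methyl 2-[(2S,3S,5S)-3-chloro-5-(2-chloro-1-hydroxyethyl)-2-methyloxolan-2-yl]acetate (both carbinol epimers)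
Conditions: ICH2Cl, MeLi·LiBr, THF, −78 °C; AcOH, −78 °C
Reagents that add atoms: chloroiodomethane, ClCI
Why: Carbenoid addition: chloromethyllithium made in situ by iodine–lithium exchange adds to the aldehyde far faster than to the methyl ester, and the cold acidic quench keeps the chlorohydrin from closing to an epoxide; the new carbinol centre is removed in step 11.

Step 11
Reactants: 21 methyl 2-[(2S,3S,5S)-3-chloro-5-(2-chloro-1-hydroxyethyl)-2-methyloxolan-2-yl]acetate
Product: 22 methyl 2-[(2S,3S,5S)-3-chloro-5-(chloroacetyl)-2-methyloxolan-2-yl]acetate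
Conditions: Dess–Martin periodinane, NaHCO3, CH2Cl2, 0 °C → rt
Reagents that add atoms: none
Why: Dess–Martin oxidation under buffered, non-basic conditions gives the α-chloro ketone without epimerising the adjacent C5–H.

Step 12
Reactants: 22 methyl 2-[(2S,3S,5S)-3-chloro-5-(chloroacetyl)-2-methyloxolan-2-yl]acetate
Product: 23 methyl 2-[(2S,3S,5S)-3-chloro-5-[(2S)-1-chloro-2-hydroxypropan-2-yl]-2-methyloxolan-2-yl]acetate
Conditions: MeMgBr, CH2Cl2/Et2O, −78 °C; NH4Cl, −78 °C
Reagents that add atoms: methylmagnesium bromide, C[Mg]Br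
Why: Chelation-controlled (Cram chelate) Grignard addition: magnesium bridges the ketone oxygen and the ring oxygen O1, and methyl adds from the face of the C5 hydrogen, which sets C1′ as (S) with the hydroxyl where bromine has to end up; the ester is left alone at −78 °C.

Step 13
Reactants: 23 methyl 2-[(2S,3S,5S)-3-chloro-5-[(2S)-1-chloro-2-hydroxypropan-2-yl]-2-methyloxolan-2-yl]acetate
Product: 24 methyl 2-[(2S,3S,5S)-3-chloro-5-[(2S)-1-chloro-2-(triethylsilyloxy)propan-2-yl]-2-methyloxolan-2-yl]acetate
Conditions: Et3SiOTf, 2,6-lutidine, CH2Cl2, −78 → 0 °C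
Reagents that add atoms: triethylsilyl trifluoromethanesulfonate, CC[Si](CC)(CC)OS(=O)(=O)C(F)(F)F
Why: Silylation of the tertiary alcohol with a silyl triflate and a weak hindered base protects the chlorohydrin against epoxide closure and against lactol formation with the aldehyde made in step 14.

Step 14
Reactants: 24 methyl 2-[(2S,3S,5S)-3-chloro-5-[(2S)-1-chloro-2-(triethylsilyloxy)propan-2-yl]-2-methyloxolan-2-yl]acetate
Product: 25 [(2S,3S,5S)-3-chloro-5-[(2S)-1-chloro-2-(triethylsilyloxy)propan-2-yl]-2-methyloxolan-2-yl]acetaldehyde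
Conditions: DIBAL-H (1.1 equiv), CH2Cl2, −78 °C; Rochelle salt
Reagents that add atoms: none
Why: Partial ester reduction with DIBAL-H at −78 °C stops at the aluminium hemiacetal (held by the β ring oxygen), which gives the aldehyde on work-up.

Step 15
Reactants: 25 [(2S,3S,5S)-3-chloro-5-[(2S)-1-chloro-2-(triethylsilyloxy)propan-2-yl]-2-methyloxolan-2-yl]acetaldehyde
Product: 26 (2S,3S,5S)-3-chloro-5-[(2S)-1-chloro-2-(triethylsilyloxy)propan-2-yl]-2-methyl-2-[2-(triethylsilyloxy)ethenyl]oxolane (E/Z mixture)
Conditions: Et3SiOTf, Et3N, CH2Cl2, −78 → 0 °C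
Reagents that add atoms: triethylsilyl trifluoromethanesulfonate, CC[Si](CC)(CC)OS(=O)(=O)C(F)(F)F
Why: Soft enolisation of the aldehyde with a silyl triflate and triethylamine gives the silyl enol ether without a free enolate, so β-elimination of the ring oxygen is avoided.

Step 16
Reactants: 26 (2S,3S,5S)-3-chloro-5-[(2S)-1-chloro-2-(triethylsilyloxy)propan-2-yl]-2-methyl-2-[2-(triethylsilyloxy)ethenyl]oxolane
Product: 27 (2S,3S,5S)-3-chloro-5-[(2S)-1-chloro-2-(triethylsilyloxy)propan-2-yl]-2-methyloxolane-2-carbaldehyde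
Conditions: O3, CH2Cl2, −78 °C; Me2S, −78 °C → rt
Reagents that add atoms: ozone, O=[O+][O-]
Why: Ozonolysis of the enol ether removes the former ketone carbon as silyl formate and leaves the non-enolisable C2 carbaldehyde (Cα).

Step 17
Reactants: 27 (2S,3S,5S)-3-chloro-5-[(2S)-1-chloro-2-(triethylsilyloxy)propan-2-yl]-2-methyloxolane-2-carbaldehyde
Product: 28 (2S,3S,5S)-2-[(E)-2-bromoethenyl]-3-chloro-5-[(2S)-1-chloro-2-(triethylsilyloxy)propan-2-yl]-2-methyloxolane
Conditions: CrBr2, CHBr3, THF, 0 → 25 °C
Reagents that add atoms: bromoform, BrC(Br)Br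
Why: Takai–Utimoto olefination: the gem-dichromium species from bromoform and Cr(II) adds to the aldehyde and eliminates to the (E)-bromoalkene, the bulky quaternary C2 favouring E; chromium(II) bromide is used so that no chloride enters the vinyl halide.

Step 18
Reactants: 28 (2S,3S,5S)-2-[(E)-2-bromoethenyl]-3-chloro-5-[(2S)-1-chloro-2-(triethylsilyloxy)propan-2-yl]-2-methyloxolane
Product: 30 (2S,3S,5S)-5-[(2S)-2-bromo-1-chloropropan-2-yl]-2-[(E)-2-bromoethenyl]-3-chloro-2-methyloxolane, via free chlorohydrin 29 (not isolated)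
Conditions: Me3SiBr (excess), MeOH (1–2 equiv), CH2Cl2, −40 → 0 °C
Reagents that add atoms: bromotrimethylsilane, C[Si](C)(C)Br
Why: Proposed new method: HBr made in situ first cleaves the silyl ether and then ionises the tertiary alcohol, whose unassisted ionisation is slowed by the β-chlorine and the β-oxygen, so that the neighbouring chlorine (chloriranium ion) or the ring oxygen (oxiranium ion) should displace water from the back and bromide then open the three-membered ion at the tertiary carbon, a double inversion that returns the (S) configuration at C1′; the closest known reaction types are the deoxybromination of tertiary alcohols with Me3SiBr/HBr and the retentive conversion of halohydrins into vicinal dihalides through halonium participation.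

**Compound list**

1 | 3-bromofuran | Brc1ccoc1 | starting material
2 | 3-bromo-2-lithiofuran | [Li]c1occc1Br | intermediate (not isolated)
3 | 3-bromo-2-methylfuran | Cc1occc1Br | intermediate
4 | 3-lithio-2-methylfuran | [Li]c1ccoc1C | intermediate (not isolated)
5 | 3-chloro-2-methylfuran | Cc1occc1Cl | intermediate
6 | 1,3-dichloroacetone | O=C(CCl)CCl | starting material
7 | chlorozinc 3-chloroprop-1-en-2-olate | C=C(CCl)O[Zn]Cl | intermediate (not isolated)
8 | 3-chloro-2-(trimethylsilyloxy)prop-1-ene | C=C(CCl)O[Si](C)(C)C | intermediate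
9 | 2-(trimethylsilyloxy)allyl cation | C=C(O[Si](C)(C)C)[CH2+] | intermediate (not isolated)
10 | O-trimethylsilyl oxocarbenium ion of 11 (racemic; one enantiomer drawn) | C[Si](C)(C)[O+]=C1C[C@@H]2C=C(Cl)[C@](C)(C1)O2 | intermediate (not isolated)
11 | rac-7-chloro-1-methyl-8-oxabicyclo[3.2.1]oct-6-en-3-one (racemic; the 1S,5R enantiomer drawn) | O=C1C[C@@H]2C=C(Cl)[C@](C)(C1)O2 | intermediate
12 | (S)-N,S-dimethyl-S-phenylsulfoximine | C[S@@](=O)(=NC)c1ccccc1 | starting material
13 | lithiated (S)-N,S-dimethyl-S-phenylsulfoximine | [Li]C[S@@](=O)(=NC)c1ccccc1 | intermediate (not isolated)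
14 | (1S,3R,5R)-7-chloro-1-methyl-3-{[(S)-N-methyl-S-phenylsulfonimidoyl]methyl}-8-oxabicyclo[3.2.1]oct-6-en-3-ol | O[C@]1(C[S@@](=O)(=NC)c3ccccc3)C[C@@H]2C=C(Cl)[C@](C)(C1)O2 | intermediate
15 | (1S,5R)-7-chloro-1-methyl-8-oxabicyclo[3.2.1]oct-6-en-3-one | O=C1C[C@@H]2C=C(Cl)[C@](C)(C1)O2 | intermediate
16 | (1S,5R,7S)-7-chloro-1-methyl-8-oxabicyclo[3.2.1]octan-3-one | O=C1C[C@@H]2C[C@H](Cl)[C@](C)(C1)O2 | intermediate
17 | lithium (1S,5S,7S)-7-chloro-1-methyl-8-oxabicyclo[3.2.1]oct-3-en-3-olate | [Li]OC1=C[C@@H]2C[C@H](Cl)[C@](C)(C1)O2 | intermediate (not isolated)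
18 | (1S,5S,7S)-7-chloro-1-methyl-3-(triethylsilyloxy)-8-oxabicyclo[3.2.1]oct-3-ene | CC[Si](CC)(CC)OC1=C[C@@H]2C[C@H](Cl)[C@](C)(C1)O2 | intermediate
19 | 2-[(2S,3S,5S)-3-chloro-5-formyl-2-methyloxolan-2-yl]acetic acid | O=C[C@@H]1C[C@H](Cl)[C@](C)(CC(=O)O)O1 | intermediate (not isolated)
20 | methyl 2-[(2S,3S,5S)-3-chloro-5-formyl-2-methyloxolan-2-yl]acetate | O=C[C@@H]1C[C@H](Cl)[C@](C)(CC(=O)OC)O1 | intermediate
21 | methyl 2-[(2S,3S,5S)-3-chloro-5-(2-chloro-1-hydroxyethyl)-2-methyloxolan-2-yl]acetate (both carbinol epimers) | OC(CCl)[C@@H]1C[C@H](Cl)[C@](C)(CC(=O)OC)O1 | intermediate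
22 | methyl 2-[(2S,3S,5S)-3-chloro-5-(chloroacetyl)-2-methyloxolan-2-yl]acetate | O=C(CCl)[C@@H]1C[C@H](Cl)[C@](C)(CC(=O)OC)O1 | intermediate
23 | methyl 2-[(2S,3S,5S)-3-chloro-5-[(2S)-1-chloro-2-hydroxypropan-2-yl]-2-methyloxolan-2-yl]acetate | C[C@@](O)(CCl)[C@@H]1C[C@H](Cl)[C@](C)(CC(=O)OC)O1 | intermediate
24 | methyl 2-[(2S,3S,5S)-3-chloro-5-[(2S)-1-chloro-2-(triethylsilyloxy)propan-2-yl]-2-methyloxolan-2-yl]acetate | C[C@@](O[Si](CC)(CC)CC)(CCl)[C@@H]1C[C@H](Cl)[C@](C)(CC(=O)OC)O1 | intermediate
25 | [(2S,3S,5S)-3-chloro-5-[(2S)-1-chloro-2-(triethylsilyloxy)propan-2-yl]-2-methyloxolan-2-yl]acetaldehyde | C[C@@](O[Si](CC)(CC)CC)(CCl)[C@@H]1C[C@H](Cl)[C@](C)(CC=O)O1 | intermediate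
26 | (2S,3S,5S)-3-chloro-5-[(2S)-1-chloro-2-(triethylsilyloxy)propan-2-yl]-2-methyl-2-[2-(triethylsilyloxy)ethenyl]oxolane (E/Z mixture) | C[C@@](O[Si](CC)(CC)CC)(CCl)[C@@H]1C[C@H](Cl)[C@](C)(C=CO[Si](CC)(CC)CC)O1 | intermediate
27 | (2S,3S,5S)-3-chloro-5-[(2S)-1-chloro-2-(triethylsilyloxy)propan-2-yl]-2-methyloxolane-2-carbaldehyde | C[C@@](O[Si](CC)(CC)CC)(CCl)[C@@H]1C[C@H](Cl)[C@](C)(C=O)O1 | intermediate
28 | (2S,3S,5S)-2-[(E)-2-bromoethenyl]-3-chloro-5-[(2S)-1-chloro-2-(triethylsilyloxy)propan-2-yl]-2-methyloxolane | C[C@@](O[Si](CC)(CC)CC)(CCl)[C@@H]1C[C@H](Cl)[C@](C)(/C=C/Br)O1 | intermediate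
29 | (2S)-2-[(2S,4S,5S)-5-[(E)-2-bromoethenyl]-4-chloro-5-methyloxolan-2-yl]-1-chloropropan-2-ol | C[C@@](O)(CCl)[C@@H]1C[C@H](Cl)[C@](C)(/C=C/Br)O1 | intermediate (not isolated)
30 | (2S,3S,5S)-5-[(2S)-2-bromo-1-chloropropan-2-yl]-2-[(E)-2-bromoethenyl]-3-chloro-2-methyloxolane (CNP0172541.1) | C[C@@](Br)(CCl)[C@@H]1C[C@H](Cl)[C@](C)(/C=C/Br)O1 | target

**Step count**

Total: 18 steps. Longest linear sequence: 17 steps (steps 1, 2 and 4–18 from 3-bromofuran); step 3 is a one-step side branch.

**Three steps most likely to fail**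

Step 18 (proposed new method). The tertiary centre may ionise to an open cation and lose its configuration, a proton may be lost (E1), or bromide may open the oxiranium ion at C5 and enlarge the ring. The fallback uses known reaction types and gives up stereocontrol at C1′. It sets out from 28: HF·pyridine in THF gives the chlorohydrin 29, now isolated. Burgess reagent dehydrates 29 to (2S,3S,5S)-2-[(E)-2-bromoethenyl]-3-chloro-5-(3-chloroprop-1-en-2-yl)-2-methyloxolane F1 together with its regioisomer (2S,3S,5S)-2-[(E)-2-bromoethenyl]-3-chloro-5-(1-chloroprop-1-en-2-yl)-2-methyloxolane F2. Ionic Markovnikov addition of HBr (CH2Cl2, 0 °C) converts both alkenes into the same tertiary bromide, which should be obtained as 30 and its C1′ epimer (2S,3S,5S)-5-[(2R)-2-bromo-1-chloropropan-2-yl]-2-[(E)-2-bromoethenyl]-3-chloro-2-methyloxolane F3. The epimers are separated by preparative HPLC and the fallback comes back to the route at 30.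

Step 4 (key step). After the first C–C bond the σ-complex may lose a proton (furan alkylation at C5), or the cation may oligomerise, faster than the second bond closes the ring. The fallback sets out from 5 and generates a bromine-stabilised oxyallyl cation reductively: 1,1,3,3-tetrabromoacetone, activated Zn and B(OEt)3 in THF should give 2,4-dibromo-7-chloro-1-methyl-8-oxabicyclo[3.2.1]oct-6-en-3-one F4 as a mixture of diastereomers. Zn–Cu couple with NH4Cl in MeOH removes both α-bromines, leaves the vinyl chloride, and comes back to the route at 11.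

Step 8. The deprotonation may not discriminate enough between the two α-methylene groups, or the amide may act in the opposite sense, so that the wrong C–C bond is cleaved in step 9. The fallback sets out from 16: Baeyer–Villiger oxidation (mCPBA, NaHCO3, CH2Cl2) gives both lactones, which are constitutional isomers and separable. The lactone with oxygen between C3 and C4, (1S,6S,7S)-7-chloro-6-methyl-3,9-dioxabicyclo[4.2.1]nonan-4-one F5, is separated from (1S,6R,8S)-8-chloro-1-methyl-3,9-dioxabicyclo[4.2.1]nonan-4-one F6. K2CO3 in MeOH opens F5 to methyl 2-[(2S,3S,5S)-3-chloro-5-(hydroxymethyl)-2-methyloxolan-2-yl]acetate F7, and Dess–Martin oxidation of F7 comes back to the route at 20.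

**Further compounds**

F1 | step 18 | (2S,3S,5S)-2-[(E)-2-bromoethenyl]-3-chloro-5-(3-chloroprop-1-en-2-yl)-2-methyloxolane | C=C(CCl)[C@@H]1C[C@H](Cl)[C@](C)(/C=C/Br)O1
F2 | step 18 | (2S,3S,5S)-2-[(E)-2-bromoethenyl]-3-chloro-5-(1-chloroprop-1-en-2-yl)-2-methyloxolane (E/Z) | CC(=CCl)[C@@H]1C[C@H](Cl)[C@](C)(/C=C/Br)O1
F3 | step 18 | (2S,3S,5S)-5-[(2R)-2-bromo-1-chloropropan-2-yl]-2-[(E)-2-bromoethenyl]-3-chloro-2-methyloxolane | C[C@](Br)(CCl)[C@@H]1C[C@H](Cl)[C@](C)(/C=C/Br)O1
F4 | step 4 | 2,4-dibromo-7-chloro-1-methyl-8-oxabicyclo[3.2.1]oct-6-en-3-one (racemic; C2/C4 epimers) | O=C1C(Br)[C@@H]2C=C(Cl)[C@](C)(C1Br)O2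
F5 | step 8 | (1S,6S,7S)-7-chloro-6-methyl-3,9-dioxabicyclo[4.2.1]nonan-4-one | O1C[C@@H]2C[C@H](Cl)[C@](C)(CC1=O)O2
F6 | step 8 | (1S,6R,8S)-8-chloro-1-methyl-3,9-dioxabicyclo[4.2.1]nonan-4-one | O=C1C[C@@H]2C[C@H](Cl)[C@](C)(CO1)O2
F7 | step 8 | methyl 2-[(2S,3S,5S)-3-chloro-5-(hydroxymethyl)-2-methyloxolan-2-yl]acetate | OC[C@@H]1C[C@H](Cl)[C@](C)(CC(=O)OC)O1
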